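The data come from a simulation with made-up constants; scatter was added.

1. At time zero this flask holds 10 mM substrate, 5.0 µM enzyme and 1.0 µM impurity.

all flasks: substrate 10 mM

|  | enzyme | impurity | remark |
|---|---|---|---|
| Wednesday's | 5 µM | 0.67 µM | run made earlier |
| Sunday's | 5 µM | 1.5 µM | run made earlier |
| Monday's | 10 µM | 1 µM | run made earlier |
| flask | 5.0 µM | 1.0 µM |  |

- Wednesday's (time / h: product / %, substrate / %): 8.00: 25.1, 76.2; 15.0: 45.2, 54.5; 25.0: 70.8, 29.6; 30.0: 78.9, 20.8; 40.0: 93.2, 10.0; 50.0: 97.8, 2.3
- Sunday's (time / h: product / %, substrate / %): 8.00: 20.7, 79.1; 15.0: 38.3, 62.8; 25.0: 61.0, 41.7; 30.0: 68.4, 32.1; 40.0: 84.1, 16.5; 50.0: 93.9, 7.3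
- Monday's (time / h: product / %, substrate / %): 4.00: 25.7, 73.1; 8.00: 49.4, 48.3; 15.0: 82.6, 18.9; 25.0: 98.8, 1.7; 50.0: 100.9, 0.3

(standard deviation of a reading: 1 percentage point)

- steps thought possible: enzyme + impurity -> spent catalyst; substrate + enzyme -> product + enzyme

- apparent order in enzyme when 10% of the substrate are converted (percent change of the rate of making product for one percent more enzyme charged)

2. Follow one enzyme molecule: it turns substrate into product until it meets impurity and becomes spent catalyst.

3. Wednesday's and Sunday's runs had equal enzyme charged. At 8.00 h, the product reading in Sunday's run was 0.825 of Wednesday's, and c(enzyme) − c(impurity) in Sunday's run was 0.808 of Wednesday's.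

4. So in this flask, count the working enzyme, c(enzyme) − c(impurity), 4.00 µM. In this flask impurity is the limiting reagent of the poisoning step, with c(impurity) charged lower than c(enzyme) charged.

5. My reckoning assumes that step is over at 10% conversion, with the rate proportional to working enzyme. The order is then c(enzyme) over working enzyme, 1.25.

6. Leave the charges of this flask alone: the reckoned 1.25 holds for them.

The forecast gives 1.25, on the grounds that “The early rates scale with enzyme minus impurity, not with enzyme charged.”

7. The flask gives an order of 1.3.

    enzyme + impurity → spent catalyst (k = 9.20 × 10⁵ M⁻¹ h⁻¹)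
    substrate + enzyme → product + enzyme, rate k2*[substrate]*[enzyme]/(1 + ([substrate]/Km2)) (3.10 mM, k = 32000 M⁻¹ h⁻¹)

At 0.200 d, this flask has impurity at 0% of its charge, with enzyme at 80.0% and spent catalyst at 20.0% of the catalyst charged, while working enzyme over enzyme charged is 80.0%. With twice the enzyme and the same impurity, working enzyme becomes 9.00 µM, which is 2.25 times 4.00 µM, and the flask run with that doubled enzyme charge gives a rate factor of 2.25.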